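**Plan**

- Target: (1R,3S,4S)-4-bromo-3-chloro-1-[(4S)-4-hydroxy-6-methylhepta-1,5-dien-2-yl]-4-methylcyclohexan-1-ol. In the ring (C1 carbinol, C3 CHCl, C4 CBr) the C1 hydroxyl is cis to Br and trans to Cl, and Br and Cl are trans.
- Retrosynthetic cuts, in order: the carbinol C–H (ketone reduction) and the CH2–C(=O) bond of the side chain (allylsilane acylation); both bonds from the ring-attached sp2 carbon to its CH2 groups (ester to allylsilane); C4–Br and C3–Cl (from a C3=C4 alkene via its epoxide); ring bonds C1–C2 and C5–C6 ([4+2]).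
- Enabling feature: the carbinol carbon C1 (OH plus one carbon substituent) lies 1,4 to the C(CH3)Br carbon C4, with CHCl (C3) next to it. This is the pattern of an isoprene adduct of a 2-oxyacrylate, whose remaining C3=C4 alkene later takes both halogens.
- Forward order: a lactate-derived methylene dioxolanone and isoprene close the only ring; the ring alkene becomes epoxide, chlorohydrin and bromochloride; the ester becomes an allylsilane, then a dienone, then the carbinol.
- Stereochemistry: C1 from the (S)-lactic acid-derived acetal (diene adds anti to tert-butyl); C3 and C4 from hydroxyl-directed epoxidation, anti opening by chloride and retentive SN1 bromination; the side-chain carbinol from a reagent-controlled CBS reduction.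

Key step: step 4

Remark on the chemistry: the tertiary C1 hydroxyl stays free from step 5 to step 9 because it directs the epoxidation and its geminal ester keeps it from ionising; it is silylated only before the Lewis acid step.

Step 1
Reactants: 1 (S)-lactic acid; 2 pivalaldehyde
Product: 3 (2S,5S)-2-tert-butyl-5-methyl-1,3-dioxolan-4-one (cis)
Conditions: TsOH·H2O (cat.), H2SO4 (cat.), pentane, reflux, Dean–Stark; crystallisation at −78 °C
Reagents that add atoms: none
Why: Acid-catalysed acetalisation of an α-hydroxy acid with azeotropic removal of water (Seebach dioxolanone formation) should give the 1,3-dioxolan-4-one, the new acetal centre being set under thermodynamic control cis to the lactate methyl group and the pure cis isomer being secured by low-temperature crystallisation.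

Step 2
Reactants: 3 (2S,5S)-2-tert-butyl-5-methyl-1,3-dioxolan-4-one
Product: 4 (2R,5R)-5-bromo-2-tert-butyl-5-methyl-1,3-dioxolan-4-one (Br trans to tert-butyl; used crude)
Conditions: N-bromosuccinimide, azobis(isobutyronitrile) (cat.), CCl4 (or PhCF3), reflux
Reagents that add atoms: N-bromosuccinimide, O=C1CCC(=O)N1Br
Why: Wohl–Ziegler radical bromination should take place at the only tertiary C–H, which is activated captodatively by the ring oxygen and the carbonyl group, with bromine expected to enter trans to the tert-butyl group at a centre that is destroyed again in the next step.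

Step 3
Reactants: 4 (2R,5R)-5-bromo-2-tert-butyl-5-methyl-1,3-dioxolan-4-one
Product: 5 (2S)-2-tert-butyl-5-methylidene-1,3-dioxolan-4-one
Conditions: Et3N, Et2O, 0 °C to rt
Reagents that add atoms: none
Why: E2 dehydrobromination of the tertiary α-bromo lactone by the amine base should give the exocyclic acrylate-type alkene and leaves the acetal stereocentre untouched.

Step 4
Reactants: 5 (2S)-2-tert-butyl-5-methylidene-1,3-dioxolan-4-one; 6 isoprene
Product: 7 (2S,5R)-2-tert-butyl-8-methyl-1,3-dioxaspiro[4.5]dec-7-en-4-one
Conditions: 6 (5 equiv), toluene, 2,6-di-tert-butyl-4-methylphenol (cat.), sealed tube, 90 °C; chromatography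
Reagents that add atoms: none
Why: Thermal, concerted and suprafacial [4+2] cycloaddition (normal-electron-demand Diels–Alder reaction) of s-cis isoprene across the exocyclic C=C of 5, an α-acyloxyacrylate held in a ring; the closest known chemistry is the Diels–Alder reactivity of 2-tert-butyl-5-methylidene-1,3-dioxolan-4-ones toward cyclopentadiene and open-chain dienes. The cyclohexene ring closes by intermolecular [4+2] annulation, both σ-bonds (C5–C6 and C9–C10 of 7, that is C1–C2 and C5–C6 of the target ring) forming in the same six-electron transition state, spiro to the dioxolanone. The one new stereocentre, spiro C5, is controlled by the acetal carbon C2: the tert-butyl group screens one face of the nearly planar dioxolanone, the diene bonds anti to it, and the (2S) acetal should therefore give the (5R) configuration that becomes the (1R) carbinol of the target. The step needs para regiochemistry (methyl 1,4 to the spiro carbon), which the substrate pair secures by joining the CH2 terminus of 5, the site of its largest LUMO coefficient, to C1 of isoprene, the diene terminus with the largest HOMO coefficient; the minor meta adduct expected beside it is to be removed by chromatography or crystallisation. Endo or exo orientation is of no consequence because no further stereocentre is formed.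

Step 5
Reactants: 7 (2S,5R)-2-tert-butyl-8-methyl-1,3-dioxaspiro[4.5]dec-7-en-4-one
Product: 8 methyl (1R)-1-hydroxy-4-methylcyclohex-3-ene-1-carboxylate
Conditions: NaOMe (0.2 equiv), MeOH, 0 °C to rt
Reagents that add atoms: methanol, CO
Why: Base-catalysed transesterification (methanolysis) of the acylal lactone should open the dioxolanone, the hemiacetal alkoxide then expelling pivalaldehyde, while the quaternary carbinol centre has no α-hydrogen and cannot epimerise.

Step 6
Reactants: 8 methyl (1R)-1-hydroxy-4-methylcyclohex-3-ene-1-carboxylate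
Product: 9 methyl (1R,3R,6S)-3-hydroxy-6-methyl-7-oxabicyclo[4.1.0]heptane-3-carboxylate (epoxide oxygen cis to the hydroxyl)
Conditions: VO(acac)2 (3 mol %), t-BuOOH (anhydrous, in decane), CH2Cl2, 25–40 °C
Reagents that add atoms: tert-butyl hydroperoxide, CC(C)(C)OO
Why: Hydroxyl-directed vanadium-catalysed epoxidation (Sharpless type, as established for 4-substituted cyclohex-3-en-1-ols such as terpinen-4-ol) should deliver oxygen from the vanadate ester of the homoallylic tertiary alcohol to the alkene face syn to the hydroxyl, which sets both epoxide carbons cis to the C–OH bond.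

Step 7
Reactants: 9 methyl (1R,3R,6S)-3-hydroxy-6-methyl-7-oxabicyclo[4.1.0]heptane-3-carboxylate
Product: 10 methyl (1R,3S,4S)-3-chloro-1,4-dihydroxy-4-methylcyclohexane-1-carboxylate
Conditions: Li2CuCl4 (0.1 M in THF, 2 equiv), THF, rt; pH 7 buffer
Reagents that add atoms: Li2CuCl4, [Li+].[Li+].[Cu+2].[Cl-].[Cl-].[Cl-].[Cl-]
Why: SN2-type opening of the trisubstituted epoxide by the soft, non-acidic chloride donor Li2CuCl4 is expected at the less hindered secondary carbon with inversion (trans-diaxial, Fürst–Plattner opening), which places chlorine trans to the C1 hydroxyl and leaves the tertiary C–O bond, cis to that hydroxyl, intact.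

Step 8
Reactants: 10 methyl (1R,3S,4S)-3-chloro-1,4-dihydroxy-4-methylcyclohexane-1-carboxylate
Product: 11 methyl (1R,3S,4S)-4-bromo-3-chloro-1-hydroxy-4-methylcyclohexane-1-carboxylate
Conditions: HBr (33% in AcOH, 5 equiv), CH2Cl2, 0 °C
Reagents that add atoms: hydrogen bromide, Br
Why: SN1 substitution of the tertiary alcohol by HBr, in which the antiperiplanar vicinal chlorine shields one face of the β-chloro cation (anchimeric assistance through a chloronium-like bridged ion) so that bromide should enter at the tertiary carbon anti to chlorine with net retention, while the other tertiary hydroxyl is kept from ionising by its geminal ester.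

Step 9
Reactants: 11 methyl (1R,3S,4S)-4-bromo-3-chloro-1-hydroxy-4-methylcyclohexane-1-carboxylate
Product: 13 (1R,3S,4S)-4-bromo-3-chloro-4-methyl-1-[3-(trimethylsilyl)prop-1-en-2-yl]cyclohexan-1-ol, via bis(silylmethyl) diol 12 (not isolated)
Conditions: Me3SiCH2MgCl (6 equiv), CeCl3 (dried, 6 equiv), THF, −78 °C to rt; aq. NH4Cl; then SiO2, CH2Cl2, rt
Reagents that add atoms: (trimethylsilyl)methylmagnesium chloride, C[Si](C)(C)C[Mg]Cl
Why: Bunnelle–Narayanan allylsilane synthesis, in which CeCl3-promoted double addition of Me3SiCH2MgCl to the ester (after deprotonation of the hydroxyl) gives a bis(β-silyl) carbinol that should undergo acid-mediated Peterson elimination on silica gel to the 2-substituted allylsilane without touching any stereocentre.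

Step 10
Reactants: 13 (1R,3S,4S)-4-bromo-3-chloro-4-methyl-1-[3-(trimethylsilyl)prop-1-en-2-yl]cyclohexan-1-ol
Product: 14 [2-[(1R,3S,4S)-4-bromo-3-chloro-4-methyl-1-(trimethylsilyloxy)cyclohexyl]prop-2-en-1-yl](trimethyl)silane
Conditions: N-(trimethylsilyl)imidazole (3 equiv), CH2Cl2, rt
Reagents that add atoms: N-(trimethylsilyl)imidazole, C[Si](C)(C)n1ccnc1
Why: Silylation of the hindered tertiary alcohol with a neutral silyl donor should mask the only protic group before the Lewis acid step without exposing the allylsilane to acid.

Step 11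
Reactants: 14 [2-[(1R,3S,4S)-4-bromo-3-chloro-4-methyl-1-(trimethylsilyloxy)cyclohexyl]prop-2-en-1-yl](trimethyl)silane; 15 3-methylbut-2-enoyl chloride
Product: 16 6-[(1R,3S,4S)-4-bromo-3-chloro-4-methyl-1-(trimethylsilyloxy)cyclohexyl]-2-methylhepta-2,6-dien-4-one
Conditions: 15 (1.2 equiv) precomplexed with TiCl4 (1.1 equiv), CH2Cl2, −78 °C; aq. NaHCO3 quench at −78 °C
Reagents that add atoms: none
Why: Hosomi–Sakurai acylation, in which the TiCl4-activated acid chloride is attacked by the terminal alkene carbon of the allylsilane and the β-silyl cation loses Me3SiCl, should give the β,γ-unsaturated dienone with clean allylic transposition, as in the classical allylsilane route to ipsdienone-type dienones.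

Step 12
Reactants: 16 6-[(1R,3S,4S)-4-bromo-3-chloro-4-methyl-1-(trimethylsilyloxy)cyclohexyl]-2-methylhepta-2,6-dien-4-one
Product: 18 (1R,3S,4S)-4-bromo-3-chloro-1-[(4S)-4-hydroxy-6-methylhepta-1,5-dien-2-yl]-4-methylcyclohexan-1-ol, via O-silylated (S)-alcohol 17 (not isolated)
Conditions: (R)-Me-CBS oxazaborolidine (0.5 equiv), catecholborane (2 equiv), toluene, −78 °C; MeOH; then Bu4NF, AcOH, THF, 0 °C
Reagents that add atoms: none
Why: Corey–Bakshi–Shibata reduction, in which (R)-1-methyl-3,3-diphenyltetrahydro-1H,3H-pyrrolo[1,2-c][1,3,2]oxazaborole with catecholborane treats the alkenyl group as the large and the methylene group as the small substituent and should therefore give the (S)-allylic alcohol by 1,2-reduction (the sense that gives (S)-1-phenylethanol from acetophenone), after which buffered fluoride removes the tertiary trimethylsilyl ether without disturbing the tertiary bromide or the allylic alcohols.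

**Compound list**

1 | (S)-lactic acid | C[C@H](O)C(=O)O | starting material
2 | pivalaldehyde | CC(C)(C)C=O | starting material
3 | (2S,5S)-2-tert-butyl-5-methyl-1,3-dioxolan-4-one | C[C@@H]1O[C@H](C(C)(C)C)OC1=O | intermediate
4 | (2R,5R)-5-bromo-2-tert-butyl-5-methyl-1,3-dioxolan-4-one | C[C@]1(Br)O[C@H](C(C)(C)C)OC1=O | intermediate
5 | (2S)-2-tert-butyl-5-methylidene-1,3-dioxolan-4-one | C=C1O[C@H](C(C)(C)C)OC1=O | intermediate
6 | isoprene | C=CC(C)=C | starting material
7 | (2S,5R)-2-tert-butyl-8-methyl-1,3-dioxaspiro[4.5]dec-7-en-4-one | O=C1[C@]2(CCC(C)=CC2)O[C@H](C(C)(C)C)O1 | intermediate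
8 | methyl (1R)-1-hydroxy-4-methylcyclohex-3-ene-1-carboxylate | COC(=O)[C@@]1(O)CCC(C)=CC1 | intermediate
9 | methyl (1R,3R,6S)-3-hydroxy-6-methyl-7-oxabicyclo[4.1.0]heptane-3-carboxylate | COC(=O)[C@@]1(O)CC[C@]2(C)O[C@@H]2C1 | intermediate
10 | methyl (1R,3S,4S)-3-chloro-1,4-dihydroxy-4-methylcyclohexane-1-carboxylate | COC(=O)[C@@]1(O)CC[C@](C)(O)[C@@H](Cl)C1 | intermediate
11 | methyl (1R,3S,4S)-4-bromo-3-chloro-1-hydroxy-4-methylcyclohexane-1-carboxylate | COC(=O)[C@@]1(O)CC[C@](C)(Br)[C@@H](Cl)C1 | intermediate
12 | 2-[(1R,3S,4S)-4-bromo-3-chloro-1-hydroxy-4-methylcyclohexyl]-1,3-bis(trimethylsilyl)propan-2-ol | C[Si](C)(C)CC(O)(C[Si](C)(C)C)[C@@]1(O)CC[C@](C)(Br)[C@@H](Cl)C1 | intermediate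
13 | (1R,3S,4S)-4-bromo-3-chloro-4-methyl-1-[3-(trimethylsilyl)prop-1-en-2-yl]cyclohexan-1-ol | C=C(C[Si](C)(C)C)[C@@]1(O)CC[C@](C)(Br)[C@@H](Cl)C1 | intermediate
14 | [2-[(1R,3S,4S)-4-bromo-3-chloro-4-methyl-1-(trimethylsilyloxy)cyclohexyl]prop-2-en-1-yl](trimethyl)silane | C=C(C[Si](C)(C)C)[C@@]1(O[Si](C)(C)C)CC[C@](C)(Br)[C@@H](Cl)C1 | intermediate
15 | 3-methylbut-2-enoyl chloride | CC(C)=CC(=O)Cl | starting material
16 | 6-[(1R,3S,4S)-4-bromo-3-chloro-4-methyl-1-(trimethylsilyloxy)cyclohexyl]-2-methylhepta-2,6-dien-4-one | C=C(CC(=O)C=C(C)C)[C@@]1(O[Si](C)(C)C)CC[C@](C)(Br)[C@@H](Cl)C1 | intermediate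
17 | (4S)-6-[(1R,3S,4S)-4-bromo-3-chloro-4-methyl-1-(trimethylsilyloxy)cyclohexyl]-2-methylhepta-2,6-dien-4-ol | C=C(C[C@H](O)C=C(C)C)[C@@]1(O[Si](C)(C)C)CC[C@](C)(Br)[C@@H](Cl)C1 | intermediate
18 | (1R,3S,4S)-4-bromo-3-chloro-1-[(4S)-4-hydroxy-6-methylhepta-1,5-dien-2-yl]-4-methylcyclohexan-1-ol | C=C(C[C@H](O)C=C(C)C)[C@@]1(O)CC[C@](C)(Br)[C@@H](Cl)C1 | target

**Step count and risks**

Total step count: 12. Longest linear sequence: 12 steps (1 to 18); the route is fully linear.

Steps most likely to fail:

Step 7. Chloride may attack the tertiary epoxide carbon instead of the secondary one. The activated epoxide may also be captured inside the molecule, by the ester carbonyl (lactonisation) or, after ionisation, by the cis hydroxyl (transannular ether formation). The fallback sets out from 9. The epoxide is isomerised with diethylaluminium 2,2,6,6-tetramethylpiperidide (from Et2AlCl and lithium 2,2,6,6-tetramethylpiperidide, toluene, 0 °C), which removes a proton of the methyl group and leaves the secondary C–O bond untouched, to give methyl (1R,3R)-1,3-dihydroxy-4-methylidenecyclohexane-1-carboxylate F1. The secondary allylic hydroxyl is then replaced by chloride with inversion (PPh3, hexachloroacetone, CH2Cl2, −20 °C) to give methyl (1R,3S)-3-chloro-1-hydroxy-4-methylidenecyclohexane-1-carboxylate F2. Markovnikov addition of anhydrous HBr (CH2Cl2, −40 °C), with bromide entering anti to chlorine, comes back to the route at 11 and makes step 8 unnecessary.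

Step 8. The tertiary cation may be trapped across the ring by the cis C1 hydroxyl (7-oxabicyclo[2.2.1]heptane formation), may lose a proton (E1), or may take up bromide without face control. The fallback sets out from 9. The C1 hydroxyl is acetylated (Ac2O, 4-(dimethylamino)pyridine, Et3N, CH2Cl2) to methyl (1R,3R,6S)-3-acetoxy-6-methyl-7-oxabicyclo[4.1.0]heptane-3-carboxylate F3. This is opened with Li2CuCl4 as in step 7 to methyl (1R,3S,4S)-1-acetoxy-3-chloro-4-hydroxy-4-methylcyclohexane-1-carboxylate F4 and converted with HBr into methyl (1R,3S,4S)-1-acetoxy-4-bromo-3-chloro-4-methylcyclohexane-1-carboxylate F5, now without an internal nucleophile. Methanolysis of the acetate (K2CO3, MeOH, 0 °C) comes back to the route at 11.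

Step 11. TiCl4 may ionise the tertiary bromide (halide exchange or elimination) or strip the silyl ether, and the skipped dienone may move into conjugation during reaction or work-up. The fallback sets out from 14. The allylsilane is added to 3-methylbut-2-enal with BF3·OEt2 (CH2Cl2, −78 °C, Hosomi–Sakurai allylation) to give (4RS)-6-[(1R,3S,4S)-4-bromo-3-chloro-4-methyl-1-(trimethylsilyloxy)cyclohexyl]-2-methylhepta-2,6-dien-4-ol F6 as both carbinol epimers. Neutral oxidation of this secondary allylic alcohol with MnO2 (CH2Cl2, rt) erases the uncontrolled centre and comes back to the route at 16.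

Further compounds
F1 | step 7 | methyl (1R,3R)-1,3-dihydroxy-4-methylidenecyclohexane-1-carboxylate | COC(=O)[C@@]1(O)CCC(=C)[C@H](O)C1
F2 | step 7 | methyl (1R,3S)-3-chloro-1-hydroxy-4-methylidenecyclohexane-1-carboxylate | COC(=O)[C@@]1(O)CCC(=C)[C@@H](Cl)C1
F3 | step 8 | methyl (1R,3R,6S)-3-acetoxy-6-methyl-7-oxabicyclo[4.1.0]heptane-3-carboxylate | COC(=O)[C@@]1(OC(C)=O)CC[C@]2(C)O[C@@H]2C1
F4 | step 8 | methyl (1R,3S,4S)-1-acetoxy-3-chloro-4-hydroxy-4-methylcyclohexane-1-carboxylate | COC(=O)[C@@]1(OC(C)=O)CC[C@](C)(O)[C@@H](Cl)C1
F5 | step 8 | methyl (1R,3S,4S)-1-acetoxy-4-bromo-3-chloro-4-methylcyclohexane-1-carboxylate | COC(=O)[C@@]1(OC(C)=O)CC[C@](C)(Br)[C@@H](Cl)C1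
F6 | step 11 | (4RS)-6-[(1R,3S,4S)-4-bromo-3-chloro-4-methyl-1-(trimethylsilyloxy)cyclohexyl]-2-methylhepta-2,6-dien-4-ol | C=C(CC(O)C=C(C)C)[C@@]1(O[Si](C)(C)C)CC[C@](C)(Br)[C@@H](Cl)C1
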